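A flat line cannot tell you whether a catalyst has died or a reversible reaction has reached equilibrium, and Wednesday's run goes flat.

- Wednesday's: substrate 0.50 mM; free catalyst 2 µM; run made earlier
- flask: substrate 0.50 mM; free catalyst 1.0 µM; time 20 min

Wednesday's run (percent of the substrate charged)

| time / min | isomer of the product A / % | target / % |
|---|---|---|
| 0.333 | 21 | 16 |
| 1.00 | 21 | 32 |
| 1.50 | 20 | 35 |
| 2.50 | 17 | 38 |
| 4.00 | 16 | 39 |
| 5.00 | 20 | 38 |
| 6.00 | 20 | 35 |

(each reading ± 1.5 percentage points)

- the numbers in the tables scatter by 1.5 percentage points (one standard deviation)
- a reading or a percentage of target counts all its forms, free or not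
- no earlier run changes the charge of free catalyst; that part of a forecast is a guess

- share of isomer of the product A in isomer of the product A plus target at 2.5 s
- share of isomer of the product A in isomer of the product A plus target at 50 s
- share of isomer of the product A in isomer of the product A plus target at 20 min

1. In Wednesday's run, isomer of the product A plus target reads 55.0% at 2.50 min and 55.0% at 6.00 min. That is flat, with 45.0% of the substrate charged outside those two.

2. Catalyst is the reagent charged in the smaller amount, so write its balance. Suppose it dies in use: free catalyst plus dead catalyst equals the charge, and the run stalls when free catalyst is gone.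

3. Each catalyst in Wednesday's run then delivered 138 molecules of the two products. Call this the visible yield per catalyst, a turnover number. It is my reading and a guess, since a stall at equilibrium would look the same.

4. Your flask has 1.0 µM of catalyst, so on that guess isomer of the product A plus target stops near 27.5% of its substrate.

5. Wednesday's share of isomer of the product A read 56.8% at 20 s, when the two together stood at 37.0%, and it fell as target climbed beyond that. That guessed stop in your flask lies lower, so I expect about 56.8% at 20 min. No reading reaches 2.5 s, so I name nothing there.

The forecast gives 65%, 54% and 47%, and sees in Wednesday's late rise “a slow drift of target towards A”. At 20 min my figure is higher.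

The flask gives 28.2%, 55.9% and 57.3%.

    substrate + free catalyst ⇌ target + free catalyst, rate k1*[substrate]*[free catalyst] forward; the back reaction follows from the equilibrium constant (K = 5.63, k = 17900 M⁻¹ s⁻¹)
    target + free catalyst ⇌ isomer of the product A + free catalyst, rate k2*[free catalyst]*[target] forward; the back reaction follows from the equilibrium constant (K = 1.35, k = 3.62 × 10⁵ M⁻¹ s⁻¹)
    isomer of the product A + free catalyst ⇌ isomer of the product B + free catalyst, rate k3*[free catalyst]*[isomer of the product A] forward; the back reaction follows from the equilibrium constant (K = 3.90, k = 2790 M⁻¹ s⁻¹)
    substrate + free catalyst → spent catalyst (k = 55.9 M⁻¹ s⁻¹)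
    target ⇌ isomer of the product C (K = 2.12, k = 0.0239 s⁻¹)
    crystals ⇌ target, rate k6*(cs6 - [target]) while solid is left; crystals form when [target] > cs6 (solubility = 0.0720 mM, k = 0.338 s⁻¹)

This flask ends with isomer of the product A plus target at 31.5% against my guess of 27.5%, with 38% of the substrate left and free catalyst at 0.0682% of its charge by 10.0 min. At 0.496 min the forward making of target from substrate runs 320 times faster than the loss of substrate and free catalyst to spent catalyst. For the neighbour flask with 1.2 mM of substrate, the same yield per catalyst gives 11.5%, and that flask ends with 13.9% of the two.

The numbers in the tables stem from a simulated flask on assumed constants; scatter was added.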